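**Plan**

- Retrosynthesis: the benzylic silyl ether and the C6' methyl ether come off first. Ring B is then cut at four bonds (C2'–C3', C3'–C4', C5'–C6', C1'–C6') into an aryloxyvinyl diazoketone and methoxyacetylene.
- Enabling feature: ring B carries oxygen at C1' (ether to ring A), C4' and C6', with C4' and C6' meta across the unsubstituted C5'. A vinylketene plus an alkoxyalkyne delivers exactly this resorcinol pattern, and C1' and C2' (with its CH2O group) enter as the two vinyl carbons.
- The diazoketone is cut at the vinyl C1'–O bond (addition–elimination of the mono-prenylated ring A phenol on an enol tosylate) and at the C(=O)–CHN2 bond (acyl chloride plus diazomethane).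
- Forward: ring A is bought and prenylated. A C3 ester is formylated, tosylated, joined to ring A and turned into the diazoketone. Ring B is built last by benzannulation, then O-methylation and desilylation finish the synthesis.
- Stereochemistry: the target has no stereocentre and no stereogenic double bond. The enol ether geometry of the intermediates disappears when ring B aromatises.

Key step: step 9

Assumption: the enol ether double bond of compounds 7–11 is drawn E (oxygen trans to the carbonyl group). Because this geometry is erased on aromatisation, a minor Z isomer could be carried along.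

**Route**

Step 1
Reactants: 1 methyl 2,6-dihydroxy-4-methylbenzoate; 2 1-bromo-3-methylbut-2-ene
Product: 3 methyl 2-hydroxy-4-methyl-6-(3-methylbut-2-enyloxy)benzoate
Conditions: K2CO3 (1.1 equiv), 2 (1.05 equiv), acetone, rt → 50 °C
Reagents that add atoms: none
Why: Williamson O-alkylation; after the first ether forms, the remaining hydroxyl is held in a hydrogen bond to the ester carbonyl and is much less acidic, so one equivalent of bromide should stop at the mono-ether.

Step 2
Reactants: 4 methyl 3-hydroxypropanoate
Product: 5 methyl 3-(tert-butyldimethylsilyloxy)propanoate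
Conditions: TBSCl, imidazole, DMF, 0 °C → rt
Reagents that add atoms: tert-butyldimethylsilyl chloride, CC(C)(C)[Si](C)(C)Cl
Why: standard imidazole-promoted silylation of a primary alcohol, giving an ether that withstands the bases used later and is removed by fluoride at the end.

Step 3
Reactants: 5 methyl 3-(tert-butyldimethylsilyloxy)propanoate
Product: 6 methyl (2Z)-3-hydroxy-2-(tert-butyldimethylsilyloxymethyl)prop-2-enoate (enol form of the 2-formyl ester)
Conditions: LiN(iPr)2 (1.1 equiv), THF, −78 °C; HCO2Me, −78 → 0 °C; AcOH quench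
Reagents that add atoms: methyl formate, COC=O
Why: crossed Claisen formylation of a lithium ester enolate with a non-enolisable formate; at −78 °C the β-silyloxy enolate should be acylated faster than it expels silyloxide, and the product stays as its stabilised enolate until the mild acid quench.

Step 4
Reactants: 6 methyl (2Z)-3-hydroxy-2-(tert-butyldimethylsilyloxymethyl)prop-2-enoate
Product: 7 methyl (2E)-2-(tert-butyldimethylsilyloxymethyl)-3-(4-methylphenylsulfonyloxy)prop-2-enoate
Conditions: TsCl, Et3N, N-methylimidazole (cat.), CH2Cl2, 0 °C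
Reagents that add atoms: 4-methylbenzenesulfonyl chloride, Cc1ccc(cc1)S(Cl)(=O)=O
Why: O-sulfonylation of the enol of a formyl ester with N-methylimidazole as sulfonyl-transfer catalyst, which turns the enol oxygen into a leaving group on a vinylogous mixed anhydride; the E geometry is the one expected under amine-base conditions.

Step 5
Reactants: 3 methyl 2-hydroxy-4-methyl-6-(3-methylbut-2-enyloxy)benzoate; 7 methyl (2E)-2-(tert-butyldimethylsilyloxymethyl)-3-(4-methylphenylsulfonyloxy)prop-2-enoate
Product: 8 methyl 2-{[(1E)-3-methoxy-3-oxo-2-(tert-butyldimethylsilyloxymethyl)prop-1-enyl]oxy}-4-methyl-6-(3-methylbut-2-enyloxy)benzoate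
Conditions: Cs2CO3 (1.5 equiv), DMF, 0 °C → rt
Reagents that add atoms: none
Why: nucleophilic vinylic substitution (conjugate addition–elimination) of the caesium phenoxide on the β-tosyloxy acrylate; tosylate leaves from the intermediate ester enolate far faster than silyloxide, and the conjugated E aryl enol ether is the expected outcome.

Step 6
Reactants: 8 methyl 2-{[(1E)-3-methoxy-3-oxo-2-(tert-butyldimethylsilyloxymethyl)prop-1-enyl]oxy}-4-methyl-6-(3-methylbut-2-enyloxy)benzoate
Product: 9 (2E)-3-[2-(methoxycarbonyl)-5-methyl-3-(3-methylbut-2-enyloxy)phenoxy]-2-(tert-butyldimethylsilyloxymethyl)prop-2-enoic acid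
Conditions: LiOH·H2O (1.5 equiv), THF/H2O 3:1, 0 °C → rt; 0.5 M HCl to pH 4 at 0 °C
Reagents that add atoms: lithium hydroxide, [Li+].[OH-] (oxygen of the new carboxyl group)
Why: chemoselective saponification; the acrylate ester is unhindered whereas the ring A benzoate has two ortho oxygen substituents that block formation of the tetrahedral intermediate, and the α-substituent and donor oxygen disfavour conjugate attack of hydroxide.

Step 7
Reactants: 9 (2E)-3-[2-(methoxycarbonyl)-5-methyl-3-(3-methylbut-2-enyloxy)phenoxy]-2-(tert-butyldimethylsilyloxymethyl)prop-2-enoic acid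
Product: 11 methyl 2-{[(1E)-4-diazo-3-oxo-2-(tert-butyldimethylsilyloxymethyl)but-1-enyl]oxy}-4-methyl-6-(3-methylbut-2-enyloxy)benzoate, via acid chloride 10 (not isolated)
Conditions: 1-chloro-N,N,2-trimethylprop-1-enylamine (1.2 equiv), CH2Cl2, 0 °C → rt; then CH2N2 (4 equiv), Et2O, 0 °C
Reagents that add atoms: diazomethane, C=[N+]=[N-]; 1-chloro-N,N,2-trimethylprop-1-enylamine, CC(C)=C(Cl)N(C)C (chlorine of intermediate 10 only)
Why: neutral acid chloride formation with an α-chloroenamine followed by acylation of diazomethane (first stage of the Arndt–Eistert sequence); the trisubstituted push–pull double bond is a poor dipolarophile, so acylation should outrun pyrazoline formation, and excess diazomethane removes HCl before it can reach the silyl or prenyl ether.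

Step 8
Reactants: 12 2-chloro-1,1-dimethoxyethane (chloroacetaldehyde dimethyl acetal)
Product: 13 methoxyacetylene
Conditions: NaNH2 (3 equiv), liq. NH3, −33 °C; evaporate NH3; cold sat. aq. NaCl, distil into a cold trap, use at once as a cold solution
Reagents that add atoms: none
Why: twofold amide-induced elimination (loss of methanol, then of HCl) in liquid ammonia, after which the cold aqueous quench releases the volatile ynol ether for immediate use.

Step 9
Reactants: 11 methyl 2-{[(1E)-4-diazo-3-oxo-2-(tert-butyldimethylsilyloxymethyl)but-1-enyl]oxy}-4-methyl-6-(3-methylbut-2-enyloxy)benzoate; 13 methoxyacetylene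
Product: 18 methyl 2-[2-hydroxy-4-methoxy-6-(tert-butyldimethylsilyloxymethyl)phenoxy]-4-methyl-6-(3-methylbut-2-enyloxy)benzoate, via aryloxyvinylketene 14 (not isolated), via vinylcyclobutenone 15 (not isolated), via dienylketene 16 (not isolated), via cyclohexadienone 17 (not isolated)
Conditions: 13 (3–5 equiv), ClCH2CH2Cl, hν (medium-pressure Hg lamp, Pyrex filter), 10–20 °C, sealed Pyrex vessel; then 80 °C
Reagents that add atoms: none
Why: Photochemical Wolff rearrangement of 11 moves the alkenyl carbon C2' onto the former diazo carbon C3' and gives ketene 14; the ynol ether adds to the ketene C=C in a (2+2) cycloaddition (C3'–C4' and C5'–C6' bonds) to give cyclobutenone 15, which opens by a four-electron electrocyclic reaction (light or 80 °C) to dienylketene 16. Ring B then closes by a thermal six-electron disrotatory electrocyclisation between the ketene carbon C6' and the aryloxy-bearing vinyl carbon C1', giving cyclohexadienone 17, which tautomerises to phenol 18. The closest known reaction type is the Danheiser benzannulation of α,β-unsaturated and heteroaryl diazo ketones with alkoxy- and silyloxyalkynes, which gives resorcinol monoethers. No stereocentre is formed and the olefin geometry of 11 is lost on aromatisation. The step needs regioselectivity in the (2+2) addition, secured by the polarisation of methoxyacetylene (its unsubstituted carbon attacks the ketene carbonyl carbon, so the methoxy group ends up at C4', meta to the new hydroxyl), and chemoselectivity for the alkyne over the prenyl double bond, secured by the much higher nucleophilicity and the excess of the ynol ether. Pyrex-filtered light should spare the aryl ethers, and the trans relation of the aryloxy group to the ketene chain keeps the closing terminus unhindered.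

Step 10
Reactants: 18 methyl 2-[2-hydroxy-4-methoxy-6-(tert-butyldimethylsilyloxymethyl)phenoxy]-4-methyl-6-(3-methylbut-2-enyloxy)benzoate
Product: 19 methyl 2-[2,4-dimethoxy-6-(tert-butyldimethylsilyloxymethyl)phenoxy]-4-methyl-6-(3-methylbut-2-enyloxy)benzoate
Conditions: MeI, K2CO3, acetone, 40 °C
Reagents that add atoms: iodomethane, CI
Why: Williamson methylation of the only free phenol; the hindered benzoate, the silyl ether and the prenyl ether are inert to these conditions.

Step 11
Reactants: 19 methyl 2-[2,4-dimethoxy-6-(tert-butyldimethylsilyloxymethyl)phenoxy]-4-methyl-6-(3-methylbut-2-enyloxy)benzoate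
Product: 20 methyl 2-[2-(hydroxymethyl)-4,6-dimethoxyphenoxy]-4-methyl-6-(3-methylbut-2-enyloxy)benzoate (target)
Conditions: Bu4NF, AcOH (1:1), THF, 0 °C → rt
Reagents that add atoms: none
Why: fluoride-induced cleavage of the Si–O bond, driven by the strong Si–F bond; the acetic acid buffer keeps the medium non-basic so the methyl ester and the aryl ethers are untouched.

**Compound list**

1 | methyl 2,6-dihydroxy-4-methylbenzoate | COC(=O)c1c(O)cc(C)cc1O | starting material
2 | 1-bromo-3-methylbut-2-ene (prenyl bromide) | CC(C)=CCBr | starting material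
3 | methyl 2-hydroxy-4-methyl-6-(3-methylbut-2-enyloxy)benzoate | COC(=O)c1c(O)cc(C)cc1OCC=C(C)C | intermediate
4 | methyl 3-hydroxypropanoate | COC(=O)CCO | starting material
5 | methyl 3-(tert-butyldimethylsilyloxy)propanoate | COC(=O)CCO[Si](C)(C)C(C)(C)C | intermediate
6 | methyl (2Z)-3-hydroxy-2-(tert-butyldimethylsilyloxymethyl)prop-2-enoate (enol of methyl 2-formyl-3-(tert-butyldimethylsilyloxy)propanoate) | O/C=C(\C(=O)OC)CO[Si](C)(C)C(C)(C)C | intermediate
7 | methyl (2E)-2-(tert-butyldimethylsilyloxymethyl)-3-(4-methylphenylsulfonyloxy)prop-2-enoate | COC(=O)/C(CO[Si](C)(C)C(C)(C)C)=C/OS(=O)(=O)c1ccc(C)cc1 | intermediate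
8 | methyl 2-{[(1E)-3-methoxy-3-oxo-2-(tert-butyldimethylsilyloxymethyl)prop-1-enyl]oxy}-4-methyl-6-(3-methylbut-2-enyloxy)benzoate | COC(=O)c1c(OCC=C(C)C)cc(C)cc1O/C=C(\CO[Si](C)(C)C(C)(C)C)C(=O)OC | intermediate
9 | (2E)-3-[2-(methoxycarbonyl)-5-methyl-3-(3-methylbut-2-enyloxy)phenoxy]-2-(tert-butyldimethylsilyloxymethyl)prop-2-enoic acid | COC(=O)c1c(OCC=C(C)C)cc(C)cc1O/C=C(\CO[Si](C)(C)C(C)(C)C)C(=O)O | intermediate
10 | (2E)-3-[2-(methoxycarbonyl)-5-methyl-3-(3-methylbut-2-enyloxy)phenoxy]-2-(tert-butyldimethylsilyloxymethyl)prop-2-enoyl chloride | COC(=O)c1c(OCC=C(C)C)cc(C)cc1O/C=C(\CO[Si](C)(C)C(C)(C)C)C(Cl)=O | intermediate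
11 | methyl 2-{[(1E)-4-diazo-3-oxo-2-(tert-butyldimethylsilyloxymethyl)but-1-enyl]oxy}-4-methyl-6-(3-methylbut-2-enyloxy)benzoate | COC(=O)c1c(OCC=C(C)C)cc(C)cc1O/C=C(\CO[Si](C)(C)C(C)(C)C)C(=O)C=[N+]=[N-] | intermediate
12 | 2-chloro-1,1-dimethoxyethane (chloroacetaldehyde dimethyl acetal) | COC(CCl)OC | starting material
13 | methoxyacetylene | COC#C | intermediate
14 | methyl 2-{[(1Z)-4-oxo-2-(tert-butyldimethylsilyloxymethyl)buta-1,3-dienyl]oxy}-4-methyl-6-(3-methylbut-2-enyloxy)benzoate (aryloxyvinylketene; aryloxy trans to the ketene chain) | COC(=O)c1c(OCC=C(C)C)cc(C)cc1O/C=C(\CO[Si](C)(C)C(C)(C)C)C=C=O | intermediate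
15 | methyl 2-{[(1Z)-2-(2-methoxy-4-oxocyclobut-2-enyl)-3-(tert-butyldimethylsilyloxy)prop-1-enyl]oxy}-4-methyl-6-(3-methylbut-2-enyloxy)benzoate (racemic vinylcyclobutenone) | COC(=O)c1c(OCC=C(C)C)cc(C)cc1O/C=C(\CO[Si](C)(C)C(C)(C)C)C1C(=O)C=C1OC | intermediate
16 | methyl 2-{[(1Z,3E)-4-methoxy-6-oxo-2-(tert-butyldimethylsilyloxymethyl)hexa-1,3,5-trienyl]oxy}-4-methyl-6-(3-methylbut-2-enyloxy)benzoate (dienylketene) | COC(=O)c1c(OCC=C(C)C)cc(C)cc1O/C=C(\CO[Si](C)(C)C(C)(C)C)/C=C(OC)\C=C=O | intermediate
17 | methyl 2-{[4-methoxy-6-oxo-2-(tert-butyldimethylsilyloxymethyl)cyclohexa-2,4-dienyl]oxy}-4-methyl-6-(3-methylbut-2-enyloxy)benzoate (racemic cyclohexadienone) | COC(=O)c1c(OCC=C(C)C)cc(C)cc1OC1C(=O)C=C(OC)C=C1CO[Si](C)(C)C(C)(C)C | intermediate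
18 | methyl 2-[2-hydroxy-4-methoxy-6-(tert-butyldimethylsilyloxymethyl)phenoxy]-4-methyl-6-(3-methylbut-2-enyloxy)benzoate | COC(=O)c1c(OCC=C(C)C)cc(C)cc1Oc1c(CO[Si](C)(C)C(C)(C)C)cc(OC)cc1O | intermediate
19 | methyl 2-[2,4-dimethoxy-6-(tert-butyldimethylsilyloxymethyl)phenoxy]-4-methyl-6-(3-methylbut-2-enyloxy)benzoate | COC(=O)c1c(OCC=C(C)C)cc(C)cc1Oc1c(CO[Si](C)(C)C(C)(C)C)cc(OC)cc1OC | intermediate
20 | methyl 2-[2-(hydroxymethyl)-4,6-dimethoxyphenoxy]-4-methyl-6-(3-methylbut-2-enyloxy)benzoate | COC(=O)c1c(OCC=C(C)C)cc(C)cc1Oc1c(CO)cc(OC)cc1OC | target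

**Step count**

Total: 11 steps. Longest linear sequence: 9 steps (steps 2, 3, 4, 5, 6, 7, 9, 10, 11, from methyl 3-hydroxypropanoate). Steps 1 and 8 are side branches.

**Steps most likely to fail, with fallbacks**

Step 9 (benzannulation). The photogenerated aryloxyvinylketene may be diverted before it meets the alkyne, by dimerisation or by acylating the phenol already formed. Light-induced E/Z isomerisation may also slow the six-electron closure, and the volatile ynol ether may be lost before cycloaddition. The fallback gives up the pericyclic construction of ring B and joins a ready-made ring B by copper-mediated aryl ether coupling. It sets out from phenol 3, which is coupled with commercial 2-bromo-3,5-dimethoxybenzaldehyde (CuI, picolinic acid, K3PO4, DMSO, 90 °C; Ullmann-type coupling assisted by the ortho formyl group). This gives methyl 2-(2-formyl-4,6-dimethoxyphenoxy)-4-methyl-6-(3-methylbut-2-enyloxy)benzoate F1. Reduction of the aldehyde with NaBH4 in MeOH at 0 °C, which leaves the hindered benzoate alone, comes back to the route at compound 20.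

Step 7 (diazoketone formation). Diazomethane may add as a 1,3-dipole across the conjugated double bond, or acid released during acyl activation may strip the silyl or prenyl ether. The fallback avoids both the acyl chloride and diazomethane. It sets out from acid 9, which is coupled with N,O-dimethylhydroxylamine hydrochloride (EDC·HCl, N-methylmorpholine, CH2Cl2) to give methyl 2-{[(1E)-3-[methoxy(methyl)amino]-3-oxo-2-(tert-butyldimethylsilyloxymethyl)prop-1-enyl]oxy}-4-methyl-6-(3-methylbut-2-enyloxy)benzoate F2. MeMgBr in THF at −78 → 0 °C then gives methyl 2-{[(1E)-3-oxo-2-(tert-butyldimethylsilyloxymethyl)but-1-enyl]oxy}-4-methyl-6-(3-methylbut-2-enyloxy)benzoate F3. Its kinetic enolate (LiN(SiMe3)2, THF, −78 °C) is acylated with 2,2,2-trifluoroethyl trifluoroacetate to give methyl 2-{[(1E)-5,5,5-trifluoro-3,5-dioxo-2-(tert-butyldimethylsilyloxymethyl)pent-1-enyl]oxy}-4-methyl-6-(3-methylbut-2-enyloxy)benzoate F4. Detrifluoroacetylative diazo transfer (MsN3, Et3N, H2O, MeCN) comes back to the route at compound 11.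

Step 5 (joining ring A to the C3 unit). The phenoxide may attack sulfur and take over the sulfonyl group instead of adding to carbon, or the hydrogen-bonded, hindered phenoxide may add too slowly. The fallback replaces the sulfonate by a vinyl bromide made without any enolate chemistry. The electrophile is built from commercial methyl 2-(hydroxymethyl)prop-2-enoate: silylation (TBSCl, imidazole) gives methyl 2-(tert-butyldimethylsilyloxymethyl)prop-2-enoate F5. Addition of Br2 in CH2Cl2 at 0 °C gives methyl 2,3-dibromo-2-(tert-butyldimethylsilyloxymethyl)propanoate F6. Dehydrobromination with DBU gives methyl (2E)-3-bromo-2-(tert-butyldimethylsilyloxymethyl)prop-2-enoate F7, of which either geometric isomer would serve. The fallback sets out from phenol 3, which is joined to F7 by copper-catalysed O-vinylation (CuI, N,N-dimethylglycine, Cs2CO3, dioxane, 80 °C), a path in which no sulfonyl group can be transferred. It comes back to the route at compound 8.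

**Further compounds**

F1 | step 9 | methyl 2-(2-formyl-4,6-dimethoxyphenoxy)-4-methyl-6-(3-methylbut-2-enyloxy)benzoate | COC(=O)c1c(OCC=C(C)C)cc(C)cc1Oc1c(C=O)cc(OC)cc1OC
F2 | step 7 | methyl 2-{[(1E)-3-[methoxy(methyl)amino]-3-oxo-2-(tert-butyldimethylsilyloxymethyl)prop-1-enyl]oxy}-4-methyl-6-(3-methylbut-2-enyloxy)benzoate | COC(=O)c1c(OCC=C(C)C)cc(C)cc1O/C=C(\CO[Si](C)(C)C(C)(C)C)C(=O)N(C)OC
F3 | step 7 | methyl 2-{[(1E)-3-oxo-2-(tert-butyldimethylsilyloxymethyl)but-1-enyl]oxy}-4-methyl-6-(3-methylbut-2-enyloxy)benzoate | COC(=O)c1c(OCC=C(C)C)cc(C)cc1O/C=C(\CO[Si](C)(C)C(C)(C)C)C(C)=O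
F4 | step 7 | methyl 2-{[(1E)-5,5,5-trifluoro-3,5-dioxo-2-(tert-butyldimethylsilyloxymethyl)pent-1-enyl]oxy}-4-methyl-6-(3-methylbut-2-enyloxy)benzoate | COC(=O)c1c(OCC=C(C)C)cc(C)cc1O/C=C(\CO[Si](C)(C)C(C)(C)C)C(=O)CC(=O)C(F)(F)F
F5 | step 5 | methyl 2-(tert-butyldimethylsilyloxymethyl)prop-2-enoate | C=C(CO[Si](C)(C)C(C)(C)C)C(=O)OC
F6 | step 5 | methyl 2,3-dibromo-2-(tert-butyldimethylsilyloxymethyl)propanoate (racemic) | COC(=O)C(Br)(CBr)CO[Si](C)(C)C(C)(C)C
F7 | step 5 | methyl (2E)-3-bromo-2-(tert-butyldimethylsilyloxymethyl)prop-2-enoate | COC(=O)/C(CO[Si](C)(C)C(C)(C)C)=C/Br
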